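**Direct plan and its weak points**

A direct plan would arylate the alkene of trans-resveratrol A1 to the o-hydroxy-triarylethylene aldehyde A2 and close it to the trans-dihydrobenzofuran aldehyde A3 by an enantioselective Brønsted-acid hydroalkoxylation through a p-quinone methide. Ring C would come last: aldol condensation of the tetra-MOM ether A4 of this aldehyde with the diprenylated acetophenone A5 to the chalcone A6, organocatalytic oxa-Michael closure, then removal of six MOM groups.
Its weakest steps would be:
(a) The acid-catalysed ring closure of A2 to A3 would have to set both dihydrobenzofuran stereocentres on an unprotected pentaphenol by a reaction without precedent, with Friedel–Crafts capture of the quinone methide as an easy escape.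
(b) The oxa-Michael closure of ring C from the unactivated 2'-hydroxychalcone A6 is slow and reversible, so C2 would be set with modest control at the most advanced stage and corrected by separating diastereomers.
(c) The resveratrol half would pass through acetylation, deacetylation, MOM protection and MOM removal within an eight-step linear sequence, protecting-group traffic that builds nothing.

**Retrosynthetic overview of the new route**

1. The flavanone is cut at C2–C1'. Ring C is closed early as a stereocentre-free chromone (rings A and C), and C2 is set last by rhodium-catalysed asymmetric 1,4-arylation, an irreversible C–C bond formation instead of a reversible C–O closure.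
2. The aryl partner is the complete dihydrobenzofuran. Ring B is a resorcinol whose O4'/C5' pair carries the furan, so furan C3 is the carbon of an aldehyde ortho to a phenol. The furan is cut at C3–aryl, C2–C3 and O1–C2 back to an o-OBoc benzaldehyde, an aryl Grignard reagent and a chiral benzylsulfonium ylide.
3. In the key step the Grignard addition releases the o-quinone methide of ring B and the ylide closes the trans-dihydrofuran on it in a [4+1] annulation. Three bonds, the ring and both of its stereocentres arise in one flask under reagent control.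
4. Ring order: ring C (step 3), dihydrofuran (step 8), union (step 10). Each phenol is masked once on a building block and unmasked once at the end.

Key step: step 8

Assumption: isothiocineole is taken as a purchasable sulfide, and the enantiomer whose benzylide gives the (2R,3R) ring is fixed in a model reaction. The benzylide of (1S,4S,5S)-isothiocineole is taken to give the (2S,3S)-epoxide of the fallback, and the (S)-bisphosphine of step 10 is taken to give (2S) as it gives (S)-3-arylcycloalkanones; if a model reaction showed the opposite sense, the mirror-image reagent would be used.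

**Route**

Step 1
Reactants: 1 2,4,6-trihydroxyacetophenone; 2 prenyl bromide (2.2 equiv)
Product: 3 2,4,6-trihydroxy-3,5-bis(3-methylbut-2-en-1-yl)acetophenone
Conditions: DBU (2.2 equiv), THF, 0 °C → rt
Reagents that add atoms: none
Why: C-alkylation of the phloroglucinol-type phenoxide at its two free ring carbons (double C-prenylation) is a known reaction of this ketone; O-prenyl and mono-prenyl by-products would be removed by chromatography.

Step 2
Reactants: 3 2,4,6-trihydroxy-3,5-bis(3-methylbut-2-en-1-yl)acetophenone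
Product: 4 1-[2-hydroxy-4,6-bis(ethoxymethoxy)-3,5-bis(3-methylbut-2-en-1-yl)phenyl]ethan-1-one
Conditions: EtOCH2Cl (2.3 equiv), iPr2NEt, CH2Cl2, 0 °C → rt
Reagents that add atoms: chloromethyl ethyl ether CCOCCl
Why: O-alkylation to acetal ethers should stop after two, because the last ortho OH is hydrogen-bonded to the acetyl carbonyl; this is the phenol that closes ring C (ethoxymethyl is chosen for ring A only for the less volatile chloro ether and is cleaved together with the MOM groups).

Step 3
Reactants: 4 1-[2-hydroxy-4,6-bis(ethoxymethoxy)-3,5-bis(3-methylbut-2-en-1-yl)phenyl]ethan-1-one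
Product: 6 5,7-bis(ethoxymethoxy)-6,8-bis(3-methylbut-2-en-1-yl)-4H-chromen-4-one, via enaminone 5 (not isolated)
Conditions: Me2NCH(OMe)2 (3 equiv), toluene, 95 °C; then AcOH (10 equiv), toluene, 60 °C
Reagents that add atoms: N,N-dimethylformamide dimethyl acetal COC(OC)N(C)C
Why: Condensation of the methyl ketone with the amide acetal gives the enaminone, and mild acid induces intramolecular oxa-Michael addition of the free phenol with loss of dimethylamine (enaminone chromone synthesis), which closes ring C without a stereocentre and should spare the acetals and prenyl groups.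

Step 4
Reactants: 7 5-bromo-2,4-dihydroxybenzaldehyde
Product: 9 tert-butyl 4-bromo-2-formyl-5-(methoxymethoxy)phenyl carbonate, via 5-bromo-2-hydroxy-4-(methoxymethoxy)benzaldehyde 8 (not isolated)
Conditions: MOMCl (1.05 equiv), iPr2NEt, CH2Cl2, 0 °C; then Boc2O (1.3 equiv), DMAP (10 mol%), rt
Reagents that add atoms: chloromethyl methyl ether COCCl; di-tert-butyl dicarbonate CC(C)(C)OC(=O)OC(=O)OC(C)(C)C
Why: The 4-OH (para to the formyl group, not hydrogen-bonded) is alkylated first, and DMAP-catalysed acylation then turns the chelated 2-OH into the tert-butyl carbonate that later triggers o-quinone methide formation (selective phenol protection, carbonate formation).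

Step 5
Reactants: 10 5-bromobenzene-1,3-diol
Product: 11 1-bromo-3,5-bis(methoxymethoxy)benzene
Conditions: MOMCl (2.5 equiv), iPr2NEt, CH2Cl2, 0 °C → rt
Reagents that add atoms: chloromethyl methyl ether COCCl
Why: O-alkylation of both phenols (MOM protection) gives an aryl bromide that tolerates magnesium insertion.

Step 6
Reactants: 12 4-hydroxybenzyl alcohol
Product: 13 [4-(methoxymethoxy)phenyl]methanol
Conditions: MOMCl (1.05 equiv), K2CO3, acetone, 0 °C → rt
Reagents that add atoms: chloromethyl methyl ether COCCl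
Why: K2CO3 deprotonates only the phenol, so the phenoxide is alkylated and the benzylic alcohol stays free (chemoselective Williamson-type etherification).

Step 7
Reactants: 13 [4-(methoxymethoxy)phenyl]methanol; 14 isothiocineole
Product: 16 6-[4-(methoxymethoxy)benzyl]-4,7,7-trimethyl-6-thiabicyclo[3.2.1]octan-6-ium tetrafluoroborate, via 1-(bromomethyl)-4-(methoxymethoxy)benzene 15 (not isolated)
Conditions: CBr4, PPh3, CH2Cl2, 0 °C; then 14 (1.0 equiv), NaBF4, CH2Cl2/H2O, rt
Reagents that add atoms: sodium tetrafluoroborate [Na+].F[B-](F)(F)F; carbon tetrabromide BrC(Br)(Br)Br (its bromine is carried only in intermediate 15)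
Why: Appel bromination under neutral conditions, then SN2 S-alkylation of the sulfide on its less hindered lone pair and anion exchange, should give a single crystalline sulfonium diastereomer (sulfonium salt formation).

Step 8
Reactants: 9 tert-butyl 4-bromo-2-formyl-5-(methoxymethoxy)phenyl carbonate; 11 1-bromo-3,5-bis(methoxymethoxy)benzene; 16 sulfonium tetrafluoroborate
Product: 20 (2R,3R)-5-bromo-3-[3,5-bis(methoxymethoxy)phenyl]-6-(methoxymethoxy)-2-[4-(methoxymethoxy)phenyl]-2,3-dihydro-1-benzofuran, via aryl Grignard reagent 17 (not isolated), via o-quinone methide 18 (not isolated), via sulfonium ylide 19 (not isolated)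
Conditions: 11, Mg, THF, 25 °C; add (1.05 equiv) to 9, THF, −78 °C; then 16 (1.3 equiv; enantiomer chosen for the (2R,3R) product), LiN(SiMe3)2 (1.25 equiv), THF/CH2Cl2, −78 → −10 °C; aq NH4Cl
Reagents that add atoms: magnesium [Mg] (carried only in intermediate 17)
Why: Proposed new method: a Grignard-triggered three-component [4+1] annulation in which 17 adds to the aldehyde of 9 (C3–aryl bond), the magnesium alkoxide takes over the neighbouring Boc group and the resulting phenoxide expels tert-butyl carbonate to give the (E)-o-quinone methide 18 of ring B, which the chiral benzylsulfonium ylide 19 attacks at the exocyclic carbon (C2–C3 bond, rearomatisation) before the phenoxide displaces the sulfide (O1–C2 bond). The closest known reactions are the generation of o-quinone methides from o-OBoc benzaldehydes and Grignard reagents with in-flask trapping by a second nucleophile, the base-mediated [4+1] annulation of o-quinone methides with sulfonium ylides to trans-2,3-dihydrobenzofurans, and asymmetric epoxidation, aziridination and cyclopropanation with isothiocineole-derived benzylsulfonium ylides. The dihydrofuran ring closes in the 5-exo-tet mode by SN2 displacement with inversion at C2. C2 is controlled by the sulfide, whose bicyclic frame fixes the ylide conformation and shields one face of the carbanion, and C3 follows because addition should pass through the betaine in which the two aryl groups are anti when the phenoxide is aligned for backside attack, the arrangement that leads to the trans ring. The step needs 1,4-addition of the ylide to outrun dimerisation of 18 and its capture by tert-butoxide or residual Grignard reagent: the aldehyde is consumed at −78 °C before 18 forms on warming, the vinylogous-ester OMOM group tempers the electrophilicity of 18, and the ylide is already present in excess when 18 appears. The sulfide is set free and would be recovered.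

Step 9
Reactants: 20 (2R,3R)-5-bromo-3-[3,5-bis(methoxymethoxy)phenyl]-6-(methoxymethoxy)-2-[4-(methoxymethoxy)phenyl]-2,3-dihydro-1-benzofuran
Product: 23 {(2R,3R)-3-[3,5-bis(methoxymethoxy)phenyl]-6-(methoxymethoxy)-2-[4-(methoxymethoxy)phenyl]-2,3-dihydro-1-benzofuran-5-yl}boronic acid, via aryllithium 21 (not isolated), via lithium triisopropoxyborate 22 (not isolated)
Conditions: B(OiPr)3 (1.5 equiv), then n-BuLi (1.1 equiv), THF/toluene, −78 °C → 0 °C; aq NH4Cl
Reagents that add atoms: triisopropyl borate CC(C)OB(OC(C)C)OC(C)C; water O; n-butyllithium [Li]CCCC (its lithium is carried only in intermediates 21 and 22)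
Why: Bromine–lithium exchange with in situ borate quench and hydrolysis gives the boronic acid; exchange at −78 °C should be faster than deprotonation between the MOM ethers or at C3, so the ring and both stereocentres stay untouched.

Step 10
Reactants: 23 dihydrobenzofuranylboronic acid; 6 5,7-bis(ethoxymethoxy)-6,8-bis(3-methylbut-2-en-1-yl)-4H-chromen-4-one (1.5 equiv)
Product: 24 (2S)-2-{(2R,3R)-3-[3,5-bis(methoxymethoxy)phenyl]-6-(methoxymethoxy)-2-[4-(methoxymethoxy)phenyl]-2,3-dihydro-1-benzofuran-5-yl}-5,7-bis(ethoxymethoxy)-6,8-bis(3-methylbut-2-en-1-yl)-2,3-dihydro-4H-chromen-4-one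
Conditions: [Rh(OH)(cod)]2 (2.5 mol%), (S)-6,6'-dimethoxy-2,2'-bis[bis(3,4,5-trifluorophenyl)phosphino]-1,1'-biphenyl (5.5 mol%), toluene/H2O 10:1, 40 °C
Reagents that add atoms: none
Why: Rhodium-catalysed asymmetric 1,4-addition of an arylboronic acid to a chromone (Hayashi–Miyaura reaction) forms C2–C1' irreversibly by transmetalation, enantioface-selective insertion of C2=C3 into the aryl–rhodium bond and protonolysis, and sets C2 (S) by catalyst control; no base is added, so the flavanone cannot reopen by retro-oxa-Michael reaction, and any 2R product would be a separable diastereomer.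

Step 11
Reactants: 24 protected (2S)-flavanone
Product: 25 (2S)-2-[(2R,3R)-3-(3,5-dihydroxyphenyl)-6-hydroxy-2-(4-hydroxyphenyl)-2,3-dihydro-1-benzofuran-5-yl]-5,7-dihydroxy-6,8-bis(3-methylbut-2-en-1-yl)-2,3-dihydro-4H-chromen-4-one (target)
Conditions: HCl (2 M in MeOH), THF, 40 °C
Reagents that add atoms: none
Why: Acid-catalysed acetal exchange with methanol removes the four MOM and two ethoxymethyl groups under conditions in routine use for prenylated polyhydroxyflavanones, which should be mild enough for the prenyl groups, C2 and the trans-dihydrobenzofuran.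

**Compound list**

1 | 2,4,6-trihydroxyacetophenone | CC(=O)c1c(O)cc(O)cc1O | starting material
2 | prenyl bromide (1-bromo-3-methylbut-2-ene) | CC(C)=CCBr | starting material
3 | 2,4,6-trihydroxy-3,5-bis(3-methylbut-2-en-1-yl)acetophenone | CC(=O)c1c(O)c(CC=C(C)C)c(O)c(CC=C(C)C)c1O | intermediate
4 | 1-[2-hydroxy-4,6-bis(ethoxymethoxy)-3,5-bis(3-methylbut-2-en-1-yl)phenyl]ethan-1-one | CC(=O)c1c(O)c(CC=C(C)C)c(OCOCC)c(CC=C(C)C)c1OCOCC | intermediate
5 | (E)-3-(dimethylamino)-1-[2-hydroxy-4,6-bis(ethoxymethoxy)-3,5-bis(3-methylbut-2-en-1-yl)phenyl]prop-2-en-1-one | CN(C)/C=C/C(=O)c1c(O)c(CC=C(C)C)c(OCOCC)c(CC=C(C)C)c1OCOCC | intermediate (not isolated)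
6 | 5,7-bis(ethoxymethoxy)-6,8-bis(3-methylbut-2-en-1-yl)-4H-chromen-4-one | O=c1ccoc2c(CC=C(C)C)c(OCOCC)c(CC=C(C)C)c(OCOCC)c12 | intermediate
7 | 5-bromo-2,4-dihydroxybenzaldehyde | O=Cc1cc(Br)c(O)cc1O | starting material
8 | 5-bromo-2-hydroxy-4-(methoxymethoxy)benzaldehyde | O=Cc1cc(Br)c(OCOC)cc1O | intermediate (not isolated)
9 | tert-butyl 4-bromo-2-formyl-5-(methoxymethoxy)phenyl carbonate | O=Cc1cc(Br)c(OCOC)cc1OC(=O)OC(C)(C)C | intermediate
10 | 5-bromobenzene-1,3-diol | Oc1cc(O)cc(Br)c1 | starting material
11 | 1-bromo-3,5-bis(methoxymethoxy)benzene | COCOc1cc(Br)cc(OCOC)c1 | intermediate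
12 | 4-hydroxybenzyl alcohol | OCc1ccc(O)cc1 | starting material
13 | [4-(methoxymethoxy)phenyl]methanol | COCOc1ccc(CO)cc1 | intermediate
14 | 4,7,7-trimethyl-6-thiabicyclo[3.2.1]octane (isothiocineole, one enantiomer; configuration not encoded in the SMILES of 14, 16 and 19) | CC1CCC2CC1SC2(C)C | starting material
15 | 1-(bromomethyl)-4-(methoxymethoxy)benzene | COCOc1ccc(CBr)cc1 | intermediate (not isolated)
16 | 6-[4-(methoxymethoxy)benzyl]-4,7,7-trimethyl-6-thiabicyclo[3.2.1]octan-6-ium tetrafluoroborate (one diastereomer at sulfur, benzyl on the less hindered face) | CC1CCC2CC1[S+](Cc1ccc(OCOC)cc1)C2(C)C.F[B-](F)(F)F | intermediate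
17 | 3,5-bis(methoxymethoxy)phenylmagnesium bromide | COCOc1cc([Mg]Br)cc(OCOC)c1 | intermediate (not isolated)
18 | (6E)-4-bromo-6-{[3,5-bis(methoxymethoxy)phenyl]methylidene}-3-(methoxymethoxy)cyclohexa-2,4-dien-1-one | O=C1C=C(OCOC)C(Br)=C/C1=C\c1cc(OCOC)cc(OCOC)c1 | intermediate (not isolated)
19 | sulfonium benzylide of 16 | CC1CCC2CC1[S+]([CH-]c1ccc(OCOC)cc1)C2(C)C | intermediate (not isolated)
20 | (2R,3R)-5-bromo-3-[3,5-bis(methoxymethoxy)phenyl]-6-(methoxymethoxy)-2-[4-(methoxymethoxy)phenyl]-2,3-dihydro-1-benzofuran | Brc1cc2c(cc1OCOC)O[C@@H](c1ccc(OCOC)cc1)[C@@H]2c1cc(OCOC)cc(OCOC)c1 | intermediate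
21 | aryllithium from 20 | [Li]c1cc2c(cc1OCOC)O[C@@H](c1ccc(OCOC)cc1)[C@@H]2c1cc(OCOC)cc(OCOC)c1 | intermediate (not isolated)
22 | lithium aryl(triisopropoxy)borate from 21 | [Li+].CC(C)O[B-](OC(C)C)(OC(C)C)c1cc2c(cc1OCOC)O[C@@H](c1ccc(OCOC)cc1)[C@@H]2c1cc(OCOC)cc(OCOC)c1 | intermediate (not isolated)
23 | {(2R,3R)-3-[3,5-bis(methoxymethoxy)phenyl]-6-(methoxymethoxy)-2-[4-(methoxymethoxy)phenyl]-2,3-dihydro-1-benzofuran-5-yl}boronic acid | OB(O)c1cc2c(cc1OCOC)O[C@@H](c1ccc(OCOC)cc1)[C@@H]2c1cc(OCOC)cc(OCOC)c1 | intermediate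
24 | (2S)-2-{(2R,3R)-3-[3,5-bis(methoxymethoxy)phenyl]-6-(methoxymethoxy)-2-[4-(methoxymethoxy)phenyl]-2,3-dihydro-1-benzofuran-5-yl}-5,7-bis(ethoxymethoxy)-6,8-bis(3-methylbut-2-en-1-yl)-2,3-dihydro-4H-chromen-4-one | CC(C)=CCc1c(OCOCC)c(CC=C(C)C)c2c(c1OCOCC)C(=O)C[C@@H](c1cc3c(cc1OCOC)O[C@@H](c1ccc(OCOC)cc1)[C@@H]3c1cc(OCOC)cc(OCOC)c1)O2 | intermediate
25 | (2S)-2-[(2R,3R)-3-(3,5-dihydroxyphenyl)-6-hydroxy-2-(4-hydroxyphenyl)-2,3-dihydro-1-benzofuran-5-yl]-5,7-dihydroxy-6,8-bis(3-methylbut-2-en-1-yl)-2,3-dihydro-4H-chromen-4-one | CC(C)=CCc1c(O)c(CC=C(C)C)c2c(c1O)C(=O)C[C@@H](c1cc3c(cc1O)O[C@@H](c1ccc(O)cc1)[C@@H]3c1cc(O)cc(O)c1)O2 | target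

**Step count and risks**

Total step count: 11. Longest linear sequence: 6 steps (steps 6, 7, 8, 9, 10, 11).

Steps most likely to fail:

1. Step 8 (proposed annulation). The o-quinone methide may dimerise or be captured by tert-butoxide before the ylide adds, or facial control by the sulfide may be insufficient. The trans/cis selectivity of the conjugate addition may also be low, and a cis product could not be repaired, since epimerising C2 would lead into the enantiomeric trans series. The fallback uses known reaction types only and sets out from 8, isolated after the first stage of step 4. Silylation (TBSCl, imidazole) would give 5-bromo-2-(tert-butyldimethylsilyloxy)-4-(methoxymethoxy)benzaldehyde F1. Asymmetric sulfur-ylide epoxidation with the (1S,4S,5S)-sulfonium salt F8 (LiN(SiMe3)2, THF, −78 °C) would give the trans-(2S,3S)-epoxide F2. Copper-catalysed opening with Grignard reagent 17 (CuBr·SMe2, THF, −40 °C) at the benzylic carbon next to ring B, with inversion, would give the (1R,2R)-triarylethanol F3. Bu4NF would free the phenol F4, and catalytic camphorsulfonic acid (CH2Cl2, 0 °C) would close the ring through the p-alkoxybenzylic cation to the trans product, returning to the route at 20. In this fallback C3 comes stereospecifically from the epoxide and C2 is set under thermodynamic control.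

2. Step 10 (union). Protodeboronation of the hindered, electron-rich ortho-alkoxy boronic acid may outpace insertion into the electron-rich chromone, or the product may reopen if the medium turns basic. The fallback sets out from 20: bromine–lithium exchange (n-BuLi, −78 °C) and ZnCl2 would give the arylzinc chloride F5. This would be added to 6 with [RhCl((S)-binap)]2 and Me3SiCl in THF at 20 °C, the aprotic arylzinc variant of the 1,4-addition known for 4-quinolones and 2,3-dihydro-4-pyridones. The adduct is trapped as the silyl enol ether F6, which cannot ring-open; dilute aqueous acid would hydrolyse it, returning to the route at 24.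

3. Step 9 (boronic acid). Proton transfer to the aryllithium from the position between two MOM ethers or from C3 would scramble the site of borylation or open the dihydrofuran by β-elimination. The fallback sets out from 20: palladium-catalysed Miyaura borylation (B2pin2, KOAc, Pd(OAc)2/SPhos, dioxane, 80 °C) would give the pinacol boronate F7. Oxidative cleavage of the pinacol (NaIO4, NH4OAc, acetone/H2O) would return to the route at 23.

**Further compounds**

F1 | step 8 | 5-bromo-2-(tert-butyldimethylsilyloxy)-4-(methoxymethoxy)benzaldehyde | O=Cc1cc(Br)c(OCOC)cc1O[Si](C)(C)C(C)(C)C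
F2 | step 8 | (2S,3S)-2-[5-bromo-2-(tert-butyldimethylsilyloxy)-4-(methoxymethoxy)phenyl]-3-[4-(methoxymethoxy)phenyl]oxirane | CC(C)(C)[Si](C)(C)Oc1cc(OCOC)c(Br)cc1[C@@H]1O[C@H]1c1ccc(OCOC)cc1
F3 | step 8 | (1R,2R)-2-[5-bromo-2-(tert-butyldimethylsilyloxy)-4-(methoxymethoxy)phenyl]-2-[3,5-bis(methoxymethoxy)phenyl]-1-[4-(methoxymethoxy)phenyl]ethan-1-ol | O[C@@H](c1ccc(OCOC)cc1)[C@@H](c1cc(Br)c(OCOC)cc1O[Si](C)(C)C(C)(C)C)c1cc(OCOC)cc(OCOC)c1
F4 | step 8 | (1R,2R)-2-[5-bromo-2-hydroxy-4-(methoxymethoxy)phenyl]-2-[3,5-bis(methoxymethoxy)phenyl]-1-[4-(methoxymethoxy)phenyl]ethan-1-ol | O[C@@H](c1ccc(OCOC)cc1)[C@@H](c1cc(Br)c(OCOC)cc1O)c1cc(OCOC)cc(OCOC)c1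
F5 | step 10 | {(2R,3R)-3-[3,5-bis(methoxymethoxy)phenyl]-6-(methoxymethoxy)-2-[4-(methoxymethoxy)phenyl]-2,3-dihydro-1-benzofuran-5-yl}zinc chloride | Cl[Zn]c1cc2c(cc1OCOC)O[C@@H](c1ccc(OCOC)cc1)[C@@H]2c1cc(OCOC)cc(OCOC)c1
F6 | step 10 | (2S)-2-{(2R,3R)-3-[3,5-bis(methoxymethoxy)phenyl]-6-(methoxymethoxy)-2-[4-(methoxymethoxy)phenyl]-2,3-dihydro-1-benzofuran-5-yl}-5,7-bis(ethoxymethoxy)-6,8-bis(3-methylbut-2-en-1-yl)-4-(trimethylsilyloxy)-2H-chromene | C[Si](C)(C)OC1=C[C@@H](c2cc3c(cc2OCOC)O[C@@H](c2ccc(OCOC)cc2)[C@@H]3c2cc(OCOC)cc(OCOC)c2)Oc2c(CC=C(C)C)c(OCOCC)c(CC=C(C)C)c(OCOCC)c12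
F7 | step 9 | 2-{(2R,3R)-3-[3,5-bis(methoxymethoxy)phenyl]-6-(methoxymethoxy)-2-[4-(methoxymethoxy)phenyl]-2,3-dihydro-1-benzofuran-5-yl}-4,4,5,5-tetramethyl-1,3,2-dioxaborolane | CC1(C)OB(OC1(C)C)c1cc2c(cc1OCOC)O[C@@H](c1ccc(OCOC)cc1)[C@@H]2c1cc(OCOC)cc(OCOC)c1
F8 | step 8 | (1S,4S,5S)-6-[4-(methoxymethoxy)benzyl]-4,7,7-trimethyl-6-thiabicyclo[3.2.1]octan-6-ium tetrafluoroborate (for the fallback epoxidation, made from 13 and the corresponding enantiomer of isothiocineole by the method of step 7; one diastereomer at sulfur, left unspecified in the SMILES) | C[C@H]1CC[C@H]2C[C@@H]1[S+](Cc1ccc(OCOC)cc1)C2(C)C.F[B-](F)(F)F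
A1 | direct plan | trans-resveratrol | Oc1ccc(/C=C/c2cc(O)cc(O)c2)cc1
A2 | direct plan | 5-[(E)-1-(3,5-dihydroxyphenyl)-2-(4-hydroxyphenyl)ethenyl]-2,4-dihydroxybenzaldehyde | Oc1ccc(/C=C(/c2cc(C=O)c(O)cc2O)c2cc(O)cc(O)c2)cc1
A3 | direct plan | (2R,3R)-3-(3,5-dihydroxyphenyl)-6-hydroxy-2-(4-hydroxyphenyl)-2,3-dihydro-1-benzofuran-5-carbaldehyde | O=Cc1cc2c(cc1O)O[C@@H](c1ccc(O)cc1)[C@@H]2c1cc(O)cc(O)c1
A4 | direct plan | (2R,3R)-3-[3,5-bis(methoxymethoxy)phenyl]-6-(methoxymethoxy)-2-[4-(methoxymethoxy)phenyl]-2,3-dihydro-1-benzofuran-5-carbaldehyde | O=Cc1cc2c(cc1OCOC)O[C@@H](c1ccc(OCOC)cc1)[C@@H]2c1cc(OCOC)cc(OCOC)c1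
A5 | direct plan | 1-[2-hydroxy-4,6-bis(methoxymethoxy)-3,5-bis(3-methylbut-2-en-1-yl)phenyl]ethan-1-one | CC(=O)c1c(O)c(CC=C(C)C)c(OCOC)c(CC=C(C)C)c1OCOC
A6 | direct plan | (E)-1-[2-hydroxy-4,6-bis(methoxymethoxy)-3,5-bis(3-methylbut-2-en-1-yl)phenyl]-3-{(2R,3R)-3-[3,5-bis(methoxymethoxy)phenyl]-6-(methoxymethoxy)-2-[4-(methoxymethoxy)phenyl]-2,3-dihydro-1-benzofuran-5-yl}prop-2-en-1-one | COCOc1c(CC=C(C)C)c(O)c(C(=O)/C=C/c2cc3c(cc2OCOC)O[C@@H](c2ccc(OCOC)cc2)[C@@H]3c2cc(OCOC)cc(OCOC)c2)c(OCOC)c1CC=C(C)C
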